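It was impossible for this flask to make more product in 50 s than 0.475 mM, its turnover budget: release constant times enzyme charge times time, the yield of enzyme sitting wholly as complex.

starting material 5.0 × 10⁻⁴ M; enzyme 0.050 µM; time 50 s

- the product and crystals together standing at 50 s, as a percentage of the starting material charged
- the change that raises the amount of product and crystals together at 50 s, in percent of the starting material charged most ("none" if none brings more than 2 percentage points) (ochre / red / teal / none)
- amount of product and crystals together at 50 s, in percent of the starting material charged, after ochre

- amounts and yields of product count crystals too
- given per volume of solution although it is solid: crystals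
- run time (flask): 50 s

Enzyme binds starting material reversibly into complex, complex releases product and enzyme, and product above its solubility forms crystals. I reckoned complex to fall back at 43500 s⁻¹, faster than its release at 190 s⁻¹, so I held binding at equilibrium and took release as the rate-limiting step. The budget then pays for two things: the fraction converted, y, times the charge, plus the logarithm of charged over left, divided by 2000 M⁻¹.

Before solving this, I asked what each given was worth near half conversion.

| A percent off in | moves y by |
|---|---|
| release constant or enzyme charge | 0.32 percentage points |
| binding constant | 0.23 points |
| forward constant | 0.001 points |

Solubility and dissolution coefficient come into play once c(product) passes 0.38 mM.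

Half conversion would have cost 0.597 mM, more than the budget, and one Newton step back gave y = 41.9%. That meant c(product) of 0.209 mM, below the solubility, so I expected no crystals, ochre and red to change nothing, and teal, which doubles the budget, to win.

The forecast, with the words “so no crystals form”, gave 41.4%, slightly below my figure, 41.4% after ochre and teal as best. The simulation gave 41.4%, 41.4% after ochre, and teal with a gain of 28 points, while ochre and red brought 0 points.

    complex → enzyme + product (k1 = 190 s⁻¹)
    starting material + enzyme ⇌ complex (K2 = 2000 M⁻¹, k2 = 8.7 × 10⁷ M⁻¹ s⁻¹)
    crystals ⇌ product, rate k3*(cs3 - [product]) while solid is left; crystals form when [product] > cs3 (cs3 = 0.38 mM, k3 = 1.2 s⁻¹)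

At 23.1 s complex in the flask fell back 230 times faster than it went on, and 36.9% of the enzyme stood as complex at 50.0 s. The flask's 41.4% costs 0.474 mM by the rule, against its budget of 0.475 mM. The neighbour charged with 3.0 × 10⁻⁸ M of enzyme had a budget of 0.285 mM, and its simulated 26.3% costs 0.284 mM.

Its constants are those of an exercise; the rest is arithmetic.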